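**Assumption (one line):** core numbered as a cyclotetradecane (C1 = lactone O–CH, C2=C3 and C11=C12 the ring alkenes, C6 = CH–OAc, C7/C10 = peroxide carbons, C14 = CH bearing the acrylate carbon), so the target is (1S,6S,7R,10S,14S,2E,11Z); the L-fructose-derived Shi ketone and (S)-Me-CBS are bought.

**Retrosynthetic overview**
1. Target ⇐ C6–OH acetylation and TEMPO/PhI(OAc)2 oxidative lactonisation of the 2-methylene-1,4-diol in epidioxy triol 34.
2. 1,2-Dioxane ⇐ acid-triggered 6-exo opening (inversion at C7) of a (6S,7S)-oxirane by a C10 hydroperoxide, itself from SN2 (inversion) of a C10 allylic mesylate with peroxide 22; oxirane by Shi epoxidation, C10 carbinol by CBS reduction.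
3. 14-Membered ring ⇐ intramolecular Nozaki–Hiyama–Kishi closure of C1–C2 (alkenyl bromide onto aldehyde) in keto aldehyde 25: the key step.
4. 25 ⇐ Criegee cleavage of cyclohexenediol 24 ⇐ hydroxy ketone 8 (from (R)-carvone: C14 stereocentre, Z-C11=C12, lactone carbons) + Grignard reagent 23.
5. 23 ⇐ two C5 halves from but-3-yn-1-ol by carboalumination (one as its TBS ether, one as the free alcohol), joined by Negishi coupling. Ring order: carbocycle → oxirane → dioxane → lactone.

## East fragment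

**Step 1**
Reactants: 1 (R)-(−)-carvone
Product: 2 (R)-5-(3-chloroprop-1-en-2-yl)-2-methylcyclohex-2-en-1-one
Conditions: Ca(OCl)2, CO2 (dry ice), CH2Cl2/H2O, 0 °C
Reagents that add atoms: calcium hypochlorite, [Ca+2].[O-]Cl.[O-]Cl
Why: Ene-type allylic chlorination by HOCl attacks only the electron-rich isopropenyl group and leaves the enone and the C5 stereocentre untouched.

**Step 2**
Reactants: 2 allylic chloride
Product: 3 2-[(1R)-4-methyl-5-oxocyclohex-3-en-1-yl]prop-2-en-1-yl acetate
Conditions: KOAc, Bu4NI (cat.), DMF, 60 °C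
Reagents that add atoms: potassium acetate, CC(=O)[O-].[K+]
Why: SN2 displacement of a primary allylic chloride by acetate (SN2′ gives the same product).

**Step 3**
Reactants: 3 allylic acetate
Product: 4 (R)-5-(3-hydroxyprop-1-en-2-yl)-2-methylcyclohex-2-en-1-one
Conditions: K2CO3 (cat.), MeOH, 0 °C to rt
Reagents that add atoms: none
Why: Mild Zemplén-type transesterification frees the primary allylic alcohol without touching the enone.

**Step 4**
Reactants: 4 allylic alcohol
Product: 5 (R)-5-[3-(tert-butyldimethylsilyloxy)prop-1-en-2-yl]-2-methylcyclohex-2-en-1-one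
Conditions: TBSCl, imidazole, DMF, rt
Reagents that add atoms: tert-butyldimethylsilyl chloride, CC(C)(C)[Si](C)(C)Cl
Why: Standard silylation masks the future lactone carbonyl carbon as a robust primary TBS ether.

**Step 5**
Reactants: 5 silyl ether
Product: 8 (5S,6S)-6-hydroxy ketone, via silyl dienol ether 6 (not isolated), via silyloxy ketone 7 (not isolated)
Conditions: LDA, THF, −78 °C; TMSCl; then mCPBA, NaHCO3, CH2Cl2, −20 °C; aq. citric acid, THF, 0 °C
Reagents that add atoms: 3-chloroperbenzoic acid, O=C(OO)c1cccc(Cl)c1; chlorotrimethylsilane, C[Si](C)(C)Cl (stays only in 6 and 7)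
Why: Rubottom oxidation of the kinetic α′-enolate places OH at C6, mainly trans to the C5 substituent; this centre only serves the later glycol cleavage and is destroyed there.

## West fragment

**Step 6**
Reactants: 9 but-3-yn-1-ol
Product: 10 tert-butyl(but-3-yn-1-yloxy)dimethylsilane
Conditions: TBSCl, imidazole, CH2Cl2, rt
Reagents that add atoms: tert-butyldimethylsilyl chloride, CC(C)(C)[Si](C)(C)Cl
Why: Silylation removes the acidic OH, so the carbometalation and the later organozinc coupling run on a neutral ether.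

**Step 7**
Reactants: 10 silyl-protected butynol
Product: 12 tert-butyl{[(E)-4-iodo-3-methylbut-3-en-1-yl]oxy}dimethylsilane, via silyloxy alkenylalane 11 (not isolated)
Conditions: AlMe3 (2 equiv), Cp2ZrCl2 (20 mol %), CH2Cl2, 0 °C to rt; I2, THF, −30 °C
Reagents that add atoms: trimethylaluminium, C[Al](C)C; iodine, II
Why: Negishi Zr-catalysed syn-carboalumination of the terminal alkyne followed by iodinolysis with retention fixes the E-trisubstituted alkene, and the TBS ether is inert to AlMe3.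

**Step 8**
Reactants: 9 but-3-yn-1-ol
Product: 14 (E)-4-bromo-3-methylbut-3-en-1-ol, via O-aluminated alkenylalane 13 (not isolated)
Conditions: AlMe3 (3 equiv), Cp2ZrCl2 (25 mol %), CH2Cl2, 0 °C to rt; NBS, THF, −30 °C
Reagents that add atoms: trimethylaluminium, C[Al](C)C; N-bromosuccinimide, O=C1CCC(=O)N1Br
Why: Negishi carboalumination of the free alcohol (as its aluminium alkoxide), with bromodealumination (retention) giving the E-alkenyl bromide that later serves as the NHK donor.

**Step 9**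
Reactants: 14 bromo alcohol
Product: 15 (E)-1-bromo-4-iodo-2-methylbut-1-ene
Conditions: I2, PPh3, imidazole, CH2Cl2, 0 °C
Reagents that add atoms: iodine, II
Why: Appel-type iodination of the primary alcohol; the alkenyl bromide is inert.

**Step 10**
Reactants: 15 bromo iodide; 12 alkenyl iodide
Product: 17 {[(3E,7E)-8-bromo-3,7-dimethylocta-3,7-dien-1-yl]oxy}(tert-butyl)dimethylsilane, via alkylzinc iodide 16 (not isolated)
Conditions: Zn dust (BrCH2CH2Br/TMSCl-activated), THF, 35 °C; then 12 (1.1 equiv), Pd(PPh3)4 (5 mol %), THF, 0 °C to rt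
Reagents that add atoms: zinc, [Zn] (stays only in 16)
Why: Zinc inserts only into the sp3 C–I bond, and the Negishi coupling engages the alkenyl iodide far faster than the alkenyl bromide, with retention of both E geometries.

**Step 11**
Reactants: 17 silyl ether
Product: 18 (3E,7E)-8-bromo-3,7-dimethylocta-3,7-dien-1-ol
Conditions: TBAF, THF, 0 °C
Reagents that add atoms: none
Why: Fluoride cleaves the primary TBS ether cleanly.

**Step 12**
Reactants: 18 bromo dienol
Product: 19 (1E,5E)-1,8-dibromo-2,6-dimethylocta-1,5-diene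
Conditions: CBr4, PPh3, CH2Cl2, 0 °C
Reagents that add atoms: carbon tetrabromide, BrC(Br)(Br)Br
Why: Appel bromination gives the primary alkyl bromide needed for selective Grignard formation.

## Peroxide building block

**Step 13**
Reactants: 20 2,3-dimethylbut-2-ene
Product: 22 2-methoxyprop-2-yl hydroperoxide, via acetone O-oxide 21 (not isolated)
Conditions: O3, MeOH/CH2Cl2, −78 °C; concentrate cold
Reagents that add atoms: ozone, [O-][O+]=O; methanol, CO
Why: Ozonolysis in methanol traps the Criegee carbonyl oxide as a monoprotected hydrogen peroxide that can be alkylated once.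

## Union, macrocyclisation and end game

**Step 14**
Reactants: 19 dibromide; 8 hydroxy ketone
Product: 24 (5S,6S)-1-[(3E,7E)-8-bromo-3,7-dimethylocta-3,7-dien-1-yl]-5-[3-(TBSO)prop-1-en-2-yl]-2-methylcyclohex-2-ene-1,6-diol, via Grignard reagent 23 (not isolated)
Conditions: 19, Mg, Et2O, 35 °C; CeCl3, THF, −78 °C; add 8 pre-treated with LiHMDS (1.0 equiv), −78 to −40 °C; aq. NH4Cl
Reagents that add atoms: magnesium, [Mg] (stays only in 23)
Why: In ether Mg inserts only into the alkyl C–Br bond, and the Imamoto organocerium adds 1,2 to the enolisable enone; the new C1 carbinol centre is irrelevant because it becomes a ketone in step 15.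

**Step 15**
Reactants: 24 diol
Product: 25 (2S,4Z,9E,13E)-14-bromo-2-[3-(TBSO)prop-1-en-2-yl]-5,9,13-trimethyl-6-oxotetradeca-4,9,13-trienal
Conditions: Pb(OAc)4, K2CO3, CH2Cl2, −20 to 0 °C; use crude at once
Reagents that add atoms: none
Why: Criegee glycol cleavage opens the carvone ring, releasing the aldehyde (future C1), the Z-enone (Z fixed by the former ring) and the intact C14 stereocentre under non-epimerising conditions.

**Step 16**
Reactants: 25 keto aldehyde
Product: 26 (1S,2E,6E,11Z,14S)-1-hydroxy-3,7,11-trimethyl-14-[3-(TBSO)prop-1-en-2-yl]cyclotetradeca-2,6,11-trien-10-one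
Conditions: CrCl2 (8 equiv), NiCl2 (10 mol %), DMSO/THF 3:1, 2 mM (syringe pump), rt to 40 °C
Reagents that add atoms: none
Why: Intramolecular Nozaki–Hiyama–Kishi macrocyclisation adds the alkenylchromium (E retained) to the aldehyde only; Felkin–Anh attack anti to the branched 2-propenyl group on C14 sets C1 as S (the cis-lactone relationship), under neutral conditions that do not epimerise C14.

**Step 17**
Reactants: 26 hydroxy enone
Product: 27 C1 triethylsilyl ether of 26
Conditions: TESCl, imidazole, DMAP (cat.), DMF, 0 °C to rt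
Reagents that add atoms: chlorotriethylsilane, CC[Si](CC)(CC)Cl
Why: An acid-labile silyl ether blocks C1–OH for the mesylation and is shed in step 21.

**Step 18**
Reactants: 27 silyl ether
Product: 28 (1S,6S,7S,14S)-6,7-epoxide of 27
Conditions: L-fructose-derived Shi ketone (30 mol %), Oxone, K2CO3, Bu4NHSO4, MeCN/DMM/aq. borate buffer pH 10.5, 0 °C
Reagents that add atoms: potassium peroxymonosulfate (Oxone), [K+].[O-]S(=O)(=O)OO
Why: Shi epoxidation picks the only electron-rich, unencumbered trisubstituted alkene (C11=C12 is an enone, C2=C3 and the methylidene carry allylic oxygen), and the ent-catalyst delivers oxygen to the face giving the (6S,7S)-oxirane.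

**Step 19**
Reactants: 28 epoxy enone
Product: 29 (10R)-allylic alcohol
Conditions: (S)-Me-CBS (0.5 equiv), catecholborane, toluene, −78 °C
Reagents that add atoms: none
Why: Corey–Bakshi–Shibata reduction with the α-methylalkenyl group as the large substituent gives the (R)-carbinol by reagent control and leaves the oxirane alone.

**Step 20**
Reactants: 29 allylic alcohol; 22 2-methoxyprop-2-yl hydroperoxide
Product: 31 (10S)-10-[(2-methoxypropan-2-yl)peroxy] epoxide, via allylic mesylate 30 (not isolated)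
Conditions: Ms2O, Et3N, THF, −40 °C; then 22 (2 equiv), KOtBu (1.8 equiv), 18-crown-6, THF/DMF, −40 to 0 °C
Reagents that add atoms: methanesulfonic anhydride, CS(=O)(=O)OS(C)(=O)=O (stays only in 30)
Why: The peroxide anion displaces the secondary allylic mesylate by SN2 with inversion (R to S at C10); the chloride-free mesylation avoids allylic chloride formation.

**Step 21**
Reactants: 31 peroxyketal
Product: 34 (1S,2E,6S,7R,10S,11Z,14S)-7,10-epidioxy-14-(3-hydroxyprop-1-en-2-yl)-3,7,11-trimethylcyclotetradeca-2,11-diene-1,6-diol, via hydroperoxy epoxide 32 (not isolated), via silylated epidioxy alcohol 33 (not isolated)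
Conditions: CSA (20 mol %), CH2Cl2/MeOH 5:1, 0 °C to rt
Reagents that add atoms: none
Why: Acid unmasks the hydroperoxide, which opens the protonated oxirane 6-exo at the tertiary C7 with inversion (S to R, C6 retained) to form the 1,2-dioxane; the TES and primary TBS ethers are methanolysed in the same pot.

**Step 22**
Reactants: 34 epidioxy triol
Product: 37 deacetyl-denticulatolide, via enal 35 (not isolated), via lactol 36 (not isolated)
Conditions: TEMPO (20 mol %), PhI(OAc)2 (2.5 equiv), CH2Cl2, rt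
Reagents that add atoms: none
Why: The oxoammonium oxidant selects the primary allylic alcohol; the enal is trapped by C1–OH as a five-membered lactol and oxidised on to the cis-fused α-methylene-γ-butyrolactone, and the peroxide is inert to these conditions.

**Step 23**
Reactants: 37 deacetyl-denticulatolide
Product: 38 denticulatolide
Conditions: Ac2O, pyridine, DMAP (cat.), CH2Cl2, 0 °C to rt
Reagents that add atoms: acetic anhydride, CC(=O)OC(C)=O
Why: DMAP-catalysed acetylation of the only remaining hydroxyl (C6) completes the target without touching the stereocentres.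

## Compound list

1 | (R)-(−)-carvone | CC1=CC[C@@H](C(C)=C)CC1=O | starting material
2 | (R)-5-(3-chloroprop-1-en-2-yl)-2-methylcyclohex-2-en-1-one | CC1=CC[C@@H](C(=C)CCl)CC1=O | intermediate
3 | 2-[(1R)-4-methyl-5-oxocyclohex-3-en-1-yl]prop-2-en-1-yl acetate | CC1=CC[C@@H](C(=C)COC(C)=O)CC1=O | intermediate
4 | (R)-5-(3-hydroxyprop-1-en-2-yl)-2-methylcyclohex-2-en-1-one | CC1=CC[C@@H](C(=C)CO)CC1=O | intermediate
5 | (R)-5-[3-(tert-butyldimethylsilyloxy)prop-1-en-2-yl]-2-methylcyclohex-2-en-1-one | CC1=CC[C@@H](C(=C)CO[Si](C)(C)C(C)(C)C)CC1=O | intermediate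
6 | 1-trimethylsilyloxy-1(6),2-diene (TMS dienol ether of 5) | CC1=CC[C@@H](C(=C)CO[Si](C)(C)C(C)(C)C)C=C1O[Si](C)(C)C | intermediate
7 | (5S,6S)-6-trimethylsilyloxy derivative of 5 | CC1=CC[C@@H](C(=C)CO[Si](C)(C)C(C)(C)C)[C@H](O[Si](C)(C)C)C1=O | intermediate
8 | (5S,6S)-5-[3-(tert-butyldimethylsilyloxy)prop-1-en-2-yl]-6-hydroxy-2-methylcyclohex-2-en-1-one (major trans epimer) | CC1=CC[C@@H](C(=C)CO[Si](C)(C)C(C)(C)C)[C@H](O)C1=O | intermediate
9 | but-3-yn-1-ol | C#CCCO | starting material
10 | tert-butyl(but-3-yn-1-yloxy)dimethylsilane | C#CCCO[Si](C)(C)C(C)(C)C | intermediate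
11 | (E)-[4-(tert-butyldimethylsilyloxy)-2-methylbut-1-enyl]dimethylalane | C[Al](C)/C=C(\C)CCO[Si](C)(C)C(C)(C)C | intermediate
12 | tert-butyl{[(E)-4-iodo-3-methylbut-3-en-1-yl]oxy}dimethylsilane | I/C=C(\C)CCO[Si](C)(C)C(C)(C)C | intermediate
13 | (E)-[4-(dimethylaluminooxy)-2-methylbut-1-enyl]dimethylalane | C[Al](C)/C=C(\C)CCO[Al](C)C | intermediate
14 | (E)-4-bromo-3-methylbut-3-en-1-ol | Br/C=C(\C)CCO | intermediate
15 | (E)-1-bromo-4-iodo-2-methylbut-1-ene | Br/C=C(\C)CCI | intermediate
16 | [(E)-4-bromo-3-methylbut-3-en-1-yl]zinc iodide | Br/C=C(\C)CC[Zn]I | intermediate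
17 | {[(3E,7E)-8-bromo-3,7-dimethylocta-3,7-dien-1-yl]oxy}(tert-butyl)dimethylsilane | Br/C=C(\C)CC/C=C(\C)CCO[Si](C)(C)C(C)(C)C | intermediate
18 | (3E,7E)-8-bromo-3,7-dimethylocta-3,7-dien-1-ol | Br/C=C(\C)CC/C=C(\C)CCO | intermediate
19 | (1E,5E)-1,8-dibromo-2,6-dimethylocta-1,5-diene | Br/C=C(\C)CC/C=C(\C)CCBr | intermediate
20 | 2,3-dimethylbut-2-ene | CC(C)=C(C)C | starting material
21 | acetone O-oxide (carbonyl oxide) | CC(C)=[O+][O-] | intermediate
22 | 2-methoxyprop-2-yl hydroperoxide | COC(C)(C)OO | intermediate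
23 | [(3E,7E)-8-bromo-3,7-dimethylocta-3,7-dien-1-yl]magnesium bromide | Br/C=C(\C)CC/C=C(\C)CC[Mg]Br | intermediate
24 | (5S,6S)-1-[(3E,7E)-8-bromo-3,7-dimethylocta-3,7-dien-1-yl]-5-[3-(tert-butyldimethylsilyloxy)prop-1-en-2-yl]-2-methylcyclohex-2-ene-1,6-diol (C1 epimers) | CC1=CC[C@@H](C(=C)CO[Si](C)(C)C(C)(C)C)[C@H](O)C1(O)CC/C(C)=C/CC/C(C)=C/Br | intermediate
25 | (2S,4Z,9E,13E)-14-bromo-2-[3-(tert-butyldimethylsilyloxy)prop-1-en-2-yl]-5,9,13-trimethyl-6-oxotetradeca-4,9,13-trienal | O=C[C@@H](C/C=C(/C)C(=O)CC/C(C)=C/CC/C(C)=C/Br)C(=C)CO[Si](C)(C)C(C)(C)C | intermediate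
26 | (1S,2E,6E,11Z,14S)-1-hydroxy-3,7,11-trimethyl-14-[3-(tert-butyldimethylsilyloxy)prop-1-en-2-yl]cyclotetradeca-2,6,11-trien-10-one | O[C@H]1/C=C(\C)CC/C=C(\C)CCC(=O)/C(C)=C\C[C@H]1C(=C)CO[Si](C)(C)C(C)(C)C | intermediate
27 | C1 triethylsilyl ether of 26 | CC[Si](CC)(CC)O[C@H]1/C=C(\C)CC/C=C(\C)CCC(=O)/C(C)=C\C[C@H]1C(=C)CO[Si](C)(C)C(C)(C)C | intermediate
28 | (1S,6S,7S,14S)-6,7-epoxy-10-ketone (epoxide of 27) | CC[Si](CC)(CC)O[C@H]1/C=C(\C)CC[C@@H]2O[C@@]2(C)CCC(=O)/C(C)=C\C[C@H]1C(=C)CO[Si](C)(C)C(C)(C)C | intermediate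
29 | (1S,6S,7S,10R,14S)-6,7-epoxy-10-ol | CC[Si](CC)(CC)O[C@H]1/C=C(\C)CC[C@@H]2O[C@@]2(C)CC[C@@H](O)/C(C)=C\C[C@H]1C(=C)CO[Si](C)(C)C(C)(C)C | intermediate
30 | (10R)-methanesulfonate of 29 | CC[Si](CC)(CC)O[C@H]1/C=C(\C)CC[C@@H]2O[C@@]2(C)CC[C@@H](OS(C)(=O)=O)/C(C)=C\C[C@H]1C(=C)CO[Si](C)(C)C(C)(C)C | intermediate
31 | (1S,6S,7S,10S,14S)-6,7-epoxy-10-[(2-methoxypropan-2-yl)peroxy] compound | CC[Si](CC)(CC)O[C@H]1/C=C(\C)CC[C@@H]2O[C@@]2(C)CC[C@H](OOC(C)(C)OC)/C(C)=C\C[C@H]1C(=C)CO[Si](C)(C)C(C)(C)C | intermediate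
32 | (10S)-10-hydroperoxy-6,7-epoxide | CC[Si](CC)(CC)O[C@H]1/C=C(\C)CC[C@@H]2O[C@@]2(C)CC[C@H](OO)/C(C)=C\C[C@H]1C(=C)CO[Si](C)(C)C(C)(C)C | intermediate
33 | (1S,6S,7R,10S,14S)-7,10-epidioxy-6-ol, C1 TES and primary TBS ethers | CC[Si](CC)(CC)O[C@H]1/C=C(\C)CC[C@H](O)[C@@]2(C)CC[C@H](OO2)/C(C)=C\C[C@H]1C(=C)CO[Si](C)(C)C(C)(C)C | intermediate
34 | (1S,2E,6S,7R,10S,11Z,14S)-7,10-epidioxy-14-(3-hydroxyprop-1-en-2-yl)-3,7,11-trimethylcyclotetradeca-2,11-diene-1,6-diol | O[C@H]1/C=C(\C)CC[C@H](O)[C@@]2(C)CC[C@H](OO2)/C(C)=C\C[C@H]1C(=C)CO | intermediate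
35 | 2-substituted acrolein from 34 (primary alcohol oxidised) | O[C@H]1/C=C(\C)CC[C@H](O)[C@@]2(C)CC[C@H](OO2)/C(C)=C\C[C@H]1C(=C)C=O | intermediate
36 | lactol (cyclic hemiacetal of 35 with C1–OH) | C=C1C(O)O[C@H]2/C=C(\C)CC[C@H](O)[C@@]3(C)CC[C@H](OO3)/C(C)=C\C[C@@H]12 | intermediate
37 | deacetyl-denticulatolide (C6–OH) | C=C1C(=O)O[C@H]2/C=C(\C)CC[C@H](O)[C@@]3(C)CC[C@H](OO3)/C(C)=C\C[C@@H]12 | intermediate
38 | denticulatolide | C=C1C(=O)O[C@H]2/C=C(\C)CC[C@H](OC(C)=O)[C@@]3(C)CC[C@H](OO3)/C(C)=C\C[C@@H]12 | target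

## Step count and risks

Total steps: 23. Longest linear sequence: 15 (steps 1–5, then 14–23; the West lines 6, 7, 10–12 or 8–12, then 14–23, are equally long).

**Step 16 (macrocyclisation; C1 configuration rests on Felkin control in a ring-forming transition state).** If the closure gives mainly the wrong carbinol, substrate control is replaced by a stereoinversion. The fallback sets out from 25, which is cyclised as before to the (1R)-hydroxy enone F1. This is esterified under Mitsunobu conditions (4-nitrobenzoic acid, PPh3, DIAD, toluene, 0 °C) with SN2 inversion to the (1S)-4-nitrobenzoate F2. Methanolysis (K2CO3, MeOH) comes back to the route at 26.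

**Step 18 (site selectivity among four alkenes).** If the C2=C3 alkene competes, innate selectivity is replaced by electronic deactivation. The fallback sets out from 26, which is benzoylated (BzCl, pyridine, DMAP) to the C1 benzoate F3, so that the neighbouring alkene is switched off as in geranyl esters. Shi epoxidation then gives the epoxy benzoate F4, methanolysis (K2CO3, MeOH) the epoxy alcohol F5, and TESCl/imidazole comes back to the route at 28.

**Step 20 (SN2 of a peroxide anion at a secondary allylic mesylate; SN2′ or ionisation may compete).** If so, the O–O unit is brought in from the tertiary end instead. The fallback sets out from 28, which is treated with ethereal H2O2 and catalytic phosphomolybdic acid; this opens the oxirane at C7 with inversion. The resulting tertiary hydroperoxide closes onto the C10 ketone to the peroxyhemiketal F6. Ionic reduction (Et3SiH, TMSOTf, CH2Cl2, −78 °C) of the derived peroxycarbenium ion, with hydride entering anti to the ten-atom bridge, comes back to the route at 33, which the acid treatment of step 21 converts to 34.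

## Further compounds

F1 | step 16 | (1R)-epimer of 26 | O[C@@H]1/C=C(\C)CC/C=C(\C)CCC(=O)/C(C)=C\C[C@H]1C(=C)CO[Si](C)(C)C(C)(C)C
F2 | step 16 | (1S)-4-nitrobenzoate of 26 | O=C(O[C@H]1/C=C(\C)CC/C=C(\C)CCC(=O)/C(C)=C\C[C@H]1C(=C)CO[Si](C)(C)C(C)(C)C)c1ccc(cc1)[N+](=O)[O-]
F3 | step 18 | C1 benzoate of 26 | O=C(O[C@H]1/C=C(\C)CC/C=C(\C)CCC(=O)/C(C)=C\C[C@H]1C(=C)CO[Si](C)(C)C(C)(C)C)c1ccccc1
F4 | step 18 | (6S,7S)-epoxide of F3 | O=C(O[C@H]1/C=C(\C)CC[C@@H]2O[C@@]2(C)CCC(=O)/C(C)=C\C[C@H]1C(=C)CO[Si](C)(C)C(C)(C)C)c1ccccc1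
F5 | step 18 | (1S,6S,7S,14S)-6,7-epoxy-1-hydroxy-10-ketone (28 without TES) | O[C@H]1/C=C(\C)CC[C@@H]2O[C@@]2(C)CCC(=O)/C(C)=C\C[C@H]1C(=C)CO[Si](C)(C)C(C)(C)C
F6 | step 20 | (1S,6S,7R,14S)-7,10-epidioxy-6,10-diol (peroxyhemiketal, C10 epimers), C1 TES and primary TBS ethers | CC[Si](CC)(CC)O[C@H]1/C=C(\C)CC[C@H](O)[C@@]2(C)CCC(O)(OO2)/C(C)=C\C[C@H]1C(=C)CO[Si](C)(C)C(C)(C)C
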